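**Retrosynthetic overview**

1. The target is two identical trans-decalin halves joined through C11–C11′ (drimane numbering per half: ring A = C1–C5, C10; ring B = C5–C10; C11 on C9; second half primed). Feature used: in each ring B the tetrasubstituted C8=C9 alkene has its allylic C7 inside the ring, so C7–C8(CH3)–C9 is an allyl-cation retron, and C5 lies between the quaternary carbons C4 and C10, so a C5=C6 methylidene can attack only through C6 and lose only a C6 proton; the C2 axis through C11–C11′ lets both rings B be made at once.
2. Last disconnection: the C5–H and C5′–H centres, set by hydrogenating the C5=C6 bonds of a bis(5,8-diene) from the face anti to the C10 methyls.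
3. Key disconnection, C6–C7 and C8=C9 (twice): a C2-symmetric 1,4-diketone (carbonyls at C9 and C9′, methylidene on C5 and C5′) plus two isopropenyl units (C7, C8 and the C8 methyl). Grignard addition makes C8–C9; ionisation to the allyl cation and attack of the methylidene makes C6–C7 and leaves C8=C9.
4. The 1,4-diketone (C9–C11–C11′–C9′) is carried as a temporary furan ring and opened after the ring A ketones (C5, C5′) have been methylenated.
5. C10–C9 and C10′–C9′: twofold enantioselective enolate heteroarylation of 2,2,6-trimethylcyclohexanone on 2,5-dibromofuran sets both quaternary centres. Ring order: rings A bought, furan as temporary ring, rings B and B′ together in the key step.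

Key step: step 5

Assumption: (R)-BINAP on palladium is taken to give the (R)-configured quaternary carbon in the enolate heteroarylation; should the sense of induction be the opposite, (S)-BINAP is used in its place.

**Route**

Step 1
Reactants: 1 2,2,6-trimethylcyclohexan-1-one (racemic, two molecules per molecule of 2); 2 2,5-dibromofuran
Product: 3 2,5-bis[(1R)-1,3,3-trimethyl-2-oxocyclohexyl]furan
Conditions: Pd2(dba)3 (cat.), (R)-BINAP, NaOt-Bu, toluene, 90 °C
Reagents that add atoms: none
Why: Palladium-catalysed α-heteroarylation of a ketone enolate (enolate cross-coupling), run twice on the dibromide: 1 can enolise only towards C6, its enolate is planar so the racemate is fully used, each coupling creates a quaternary stereocentre under control of the chiral bisphosphine on palladium, the arylated ketone has no α-hydrogen left and cannot react again, and removal of the minor meso diastereomer by chromatography or crystallisation also raises the enantiomeric purity of the C2-symmetric product by statistical amplification.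

Step 2
Reactants: 3 2,5-bis[(1R)-1,3,3-trimethyl-2-oxocyclohexyl]furan
Product: 5 2,5-bis[(1S)-1,3,3-trimethyl-2-methylidenecyclohexyl]furan, via bis(β-hydroxysilane) 4 (not isolated)
Conditions: Me3SiCH2Li, THF, 0 °C to rt; water quench, crude; then KH, THF, 60 °C
Reagents that add atoms: (trimethylsilyl)methyllithium, C[Si](C)(C)C[Li]
Why: Peterson olefination: the small α-silyl carbanion adds to the non-enolisable, doubly neopentylic ketones that are too hindered for phosphorus ylides, and the potassium alkoxides of the β-hydroxysilanes then lose Me3SiOK by syn-elimination under basic conditions that spare the acid-sensitive furan and the quaternary stereocentres (the carbinol centres formed on the way are destroyed again).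

Step 3
Reactants: 5 2,5-bis[(1S)-1,3,3-trimethyl-2-methylidenecyclohexyl]furan
Product: 7 (2Z)-1,4-bis[(1S)-1,3,3-trimethyl-2-methylidenecyclohexyl]but-2-ene-1,4-dione, via furan endoperoxide 6 (not isolated)
Conditions: O2, visible light, tetraphenylporphyrin (cat.), CH2Cl2, −78 °C; then Me2S, −78 °C to rt
Reagents that add atoms: dioxygen (as singlet oxygen), O=O
Why: [4+2] Cycloaddition of singlet oxygen to the electron-rich 2,5-dialkylfuran followed by reduction of the endoperoxide with Me2S (furan to cis-ene-1,4-dione unmasking): the methylidene groups have no allylic hydrogen and lie between two quaternary carbons, so they do not react with singlet oxygen, and the (Z)-geometry is inherited from the ring.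

Step 4
Reactants: 7 (2Z)-1,4-bis[(1S)-1,3,3-trimethyl-2-methylidenecyclohexyl]but-2-ene-1,4-dione
Product: 8 1,4-bis[(1S)-1,3,3-trimethyl-2-methylidenecyclohexyl]butane-1,4-dione
Conditions: Zn dust, AcOH, rt
Reagents that add atoms: none
Why: Dissolving-metal reduction of an ene-1,4-dione (electron transfer from zinc, protonation by acetic acid) saturates only the doubly activated C11=C11′ bond and leaves the unactivated methylidene groups, the ketones and the stereocentres as they are.

Step 5
Reactants: 8 1,4-bis[(1S)-1,3,3-trimethyl-2-methylidenecyclohexyl]butane-1,4-dione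
Product: 10 1,2-bis[(8aR)-2,5,5,8a-tetramethyl-3,5,6,7,8,8a-hexahydronaphthalen-1-yl]ethane, via bis-allylic diol 9 (not isolated)
Conditions: CH2=C(CH3)MgBr, LaCl3·2LiCl (cat.), THF, 0 °C to rt; then THF exchanged for CH2Cl2, CF3CO2H, −78 to −20 °C
Reagents that add atoms: prop-1-en-2-ylmagnesium bromide, CC(=C)[Mg]Br
Why: Two Grignard 1,2-additions (LaCl3·2LiCl suppresses enolisation of the hindered ketones) form C8–C9 and C8′–C9′ and give, on acidification, the bis(tertiary allylic) diol 9. CF3CO2H then ionises each carbinol to the allyl cation C7–C8(CH3)–C9, whose primary terminus C7 is attacked by C6 of the neighbouring methylidene group, which forms C6–C7 and leaves C8=C9 as the tetrasubstituted alkene, and loss of a C6 proton from the tertiary C5 cation ends each closure. The closest known reaction type is the cation–olefin cyclisation that is initiated by a tertiary allylic alcohol and terminated by an alkene, here telescoped with the carbonyl addition that makes the initiator. Rings B and B′ each close in a 6-endo-trig mode with respect to the methylidene group (Markovnikov attack through its CH2 terminus, charge on tertiary C5), the alternative attack on C9 being excluded as a four-membered closure. No stereocentre is created, since the carbinol centres of 9 are erased and C5 becomes trigonal, and the quaternary C10 and C10′ centres are not touched because no cation is formed at them and they cannot enolise. The step needs carbon- over oxygen-alkylation and a single direction of proton loss: cyclic ether formation from the 1,4-diol is reversible under the acid while C–C bond formation is not, and C5 lies between the quaternary C4 and C10, so only a C6 hydrogen can be lost.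

Step 6
Reactants: 10 1,2-bis[(8aR)-2,5,5,8a-tetramethyl-3,5,6,7,8,8a-hexahydronaphthalen-1-yl]ethane
Product: 11 1,2-bis[(4aS,8aS)-2,5,5,8a-tetramethyl-3,4,4a,5,6,7,8,8a-octahydronaphthalen-1-yl]ethane (target)
Conditions: H2 (1–3 atm), PtO2 (cat.), EtOAc/AcOH, rt
Reagents that add atoms: none
Why: Heterogeneous catalytic hydrogenation: hydrogen is delivered to each trisubstituted C5=C6 bond from the α-face, anti to the axial C10 methyl and the axial C4 methyl, as in the hydrogenation of 4,4-dimethyl-Δ5-steroids to the 5α-series, which sets C5 and C5′ trans to the angular methyls, while the tetrasubstituted C8=C9 bonds next to quaternary C10 are not reduced on platinum under these mild conditions.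

**Compound list**

1 | 2,2,6-trimethylcyclohexan-1-one (racemic) | CC1CCCC(C)(C)C1=O | starting material
2 | 2,5-dibromofuran | Brc1ccc(Br)o1 | starting material
3 | 2,5-bis[(1R)-1,3,3-trimethyl-2-oxocyclohexyl]furan | O=C1C(C)(C)CCC[C@]1(C)c1ccc(o1)[C@@]1(C)CCCC(C)(C)C1=O | intermediate
4 | 2,5-bis{2-hydroxy-1,3,3-trimethyl-2-[(trimethylsilyl)methyl]cyclohexyl}furan (quaternary centres as in 3, carbinol centres as a mixture) | C[Si](C)(C)CC1(O)C(C)(C)CCC[C@]1(C)c1ccc(o1)[C@@]1(C)CCCC(C)(C)C1(O)C[Si](C)(C)C | intermediate
5 | 2,5-bis[(1S)-1,3,3-trimethyl-2-methylidenecyclohexyl]furan | C=C1C(C)(C)CCC[C@]1(C)c1ccc(o1)[C@@]1(C)CCCC(C)(C)C1=C | intermediate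
6 | 1,4-bis[(1S)-1,3,3-trimethyl-2-methylidenecyclohexyl]-2,3,7-trioxabicyclo[2.2.1]hept-5-ene | C=C1C(C)(C)CCC[C@]1(C)C23C=CC(O2)(OO3)[C@@]1(C)CCCC(C)(C)C1=C | intermediate
7 | (2Z)-1,4-bis[(1S)-1,3,3-trimethyl-2-methylidenecyclohexyl]but-2-ene-1,4-dione | C=C1C(C)(C)CCC[C@]1(C)C(=O)/C=C\C(=O)[C@@]1(C)CCCC(C)(C)C1=C | intermediate
8 | 1,4-bis[(1S)-1,3,3-trimethyl-2-methylidenecyclohexyl]butane-1,4-dione | C=C1C(C)(C)CCC[C@]1(C)C(=O)CCC(=O)[C@@]1(C)CCCC(C)(C)C1=C | intermediate
9 | 2,7-dimethyl-3,6-bis[(1S)-1,3,3-trimethyl-2-methylidenecyclohexyl]octa-1,7-diene-3,6-diol (carbinol centres as a mixture) | C=C1C(C)(C)CCC[C@]1(C)C(O)(C(C)=C)CCC(O)(C(C)=C)[C@@]1(C)CCCC(C)(C)C1=C | intermediate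
10 | 1,2-bis[(8aR)-2,5,5,8a-tetramethyl-3,5,6,7,8,8a-hexahydronaphthalen-1-yl]ethane | CC1=C(CCC2=C(C)CC=C3C(C)(C)CCC[C@]23C)[C@@]2(C)CCCC(C)(C)C2=CC1 | intermediate
11 | 1,2-bis[(4aS,8aS)-2,5,5,8a-tetramethyl-3,4,4a,5,6,7,8,8a-octahydronaphthalen-1-yl]ethane | CC1=C(CCC2=C(C)CC[C@H]3C(C)(C)CCC[C@]23C)[C@@]2(C)CCCC(C)(C)[C@@H]2CC1 | target

**Step count and risks**

Total step count: 6. Longest linear sequence: 6 steps (from 1 or 2 to 11).

Steps most likely to fail:

1. Step 5. The second Grignard addition to the hindered, enolisable 1,4-diketone may stall at the cyclic hemiketal stage. The cations may also be diverted into cyclic ether formation, into methyl migration towards the C5 cation, or into acid-induced double-bond migration. The fallback sets out from 8 and makes the two bonds in separate operations with a non-protic trigger. The Grignard addition is run alone and diol 9 is isolated. PBr3 with pyridine then converts 9 with allylic transposition into 1,8-dibromo-2,7-dimethyl-3,6-bis[(1S)-1,3,3-trimethyl-2-methylidenecyclohexyl]octa-2,6-diene F1, in which C8=C9 is already in place and no hydroxyl group is left. AgBF4 with 2,6-di-tert-butyl-4-methylpyridine in CH2Cl2 at −78 °C abstracts bromide, and the buffered allyl cations close rings B through C6–C7. The fallback comes back to the route at 10.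

2. Step 1. The second coupling on the furan may stall, the dibromide may decompose under the basic conditions, or catalyst control may erode in the second bond formation. The fallback sets out from 1 and builds the two C–C bonds one at a time. The same enantioselective enolate heteroarylation with commercial 2-bromofuran gives (2R)-2-(furan-2-yl)-2,6,6-trimethylcyclohexan-1-one F2. Bromination of the free furan α-position with N-bromosuccinimide gives (2R)-2-(5-bromofuran-2-yl)-2,6,6-trimethylcyclohexan-1-one F3. A second enolate heteroarylation of 1 with F3 comes back to the route at 3.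

3. Step 6. Reduction of the doubly neopentylic C5=C6 bonds may be slow, the double bond may migrate into conjugation on the metal surface, or hydrogen delivery may show poor facial selectivity. The fallback sets out from 10 and replaces surface hydrogenation by hydrogen-atom-transfer hydrogenation (Mn(dpm)3, PhSiH3, t-BuOOH, i-PrOH). The tertiary C5 radical formed by hydrogen-atom transfer to C6 takes its second hydrogen from the less hindered α-face and gives the thermodynamically favoured trans ring fusion, while the more hindered tetrasubstituted alkenes react far more slowly. It comes back to the route at 11 and makes no new compound (none F0).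

**Further compounds**

F1 | step 5 | 1,8-dibromo-2,7-dimethyl-3,6-bis[(1S)-1,3,3-trimethyl-2-methylidenecyclohexyl]octa-2,6-diene (E/Z mixture) | C=C1C(C)(C)CCC[C@]1(C)C(=C(C)CBr)CCC(=C(C)CBr)[C@@]1(C)CCCC(C)(C)C1=C
F2 | step 1 | (2R)-2-(furan-2-yl)-2,6,6-trimethylcyclohexan-1-one | O=C1C(C)(C)CCC[C@]1(C)c1ccco1
F3 | step 1 | (2R)-2-(5-bromofuran-2-yl)-2,6,6-trimethylcyclohexan-1-one | O=C1C(C)(C)CCC[C@]1(C)c1ccc(Br)o1
F0 | step 6 | none | none
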